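Both C7=C8 bonds are cut, giving crocetindial and two equivalents of one (R)-α-cyclogeranyl C10 sulfone, so the cyclohexene ring is built once. The ring rests on a [4+2] annulation that exploits its C1 gem-dimethyl carbon, the C2 methylene and the methyl-bearing C4=C5 alkene. An alkoxy radical on the C7 oxygen takes a hydrogen from a tert-butyl methyl (future C2), the C2 radical adds to vinyltriphenylphosphonium bromide (C2–C3), and the derived ylide closes on the C5 methyl ketone (C4=C5). The precursor is an acyclic tert-butyl β-oxy ketone whose single stereocentre (C6) comes from an Evans aldol reaction.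

Key step: step 6

Assumption: all-E crocetindial (8,8'-diapocarotene-8,8'-dial) is taken as a purchasable C20 building block; ring atoms carry carotenoid numbers (C1 = CMe2, C5 = methyl-bearing alkene carbon, C6 = stereocentre, C7 = exocyclic carbon).

**Step 1**
Reactants: 1 (R)-4-benzyl-1,3-oxazolidin-2-one; 2 3,3-dimethylbutanoyl chloride
Product: 3 (4R)-4-benzyl-3-(3,3-dimethylbutanoyl)-1,3-oxazolidin-2-one
Conditions: n-BuLi, THF, −78 °C; then 2, −78 → 0 °C
Reagents that add atoms: none
Why: N-acylation of the lithiated oxazolidinone by the acid chloride should install the tert-butylacetyl chain that later supplies C1, C2, C6 and the gem-dimethyl groups.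

**Step 2**
Reactants: 3 (4R)-4-benzyl-3-(3,3-dimethylbutanoyl)-1,3-oxazolidin-2-one; 4 acetaldehyde
Product: 5 (4R)-4-benzyl-3-[(2R,3S)-2-tert-butyl-3-hydroxybutanoyl]-1,3-oxazolidin-2-one
Conditions: Bu2BOTf, iPr2NEt, CH2Cl2, −78 → 0 °C; 4, −78 → 0 °C; then pH 7 buffer, MeOH, 30% H2O2, 0 °C
Reagents that add atoms: none
Why: Evans syn-aldol reaction: the Z-boron enolate should react through a chair Zimmerman–Traxler transition state on the face opposite the benzyl group, which fixes the future C6 centre (the carbinol centre is destroyed in step 5).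

**Step 3**
Reactants: 5 (4R)-4-benzyl-3-[(2R,3S)-2-tert-butyl-3-hydroxybutanoyl]-1,3-oxazolidin-2-one
Product: 6 (2S,3S)-2-tert-butylbutane-1,3-diol
Conditions: LiBH4, MeOH (1 equiv), Et2O, 0 °C
Reagents that add atoms: none
Why: Reductive cleavage of the N-acyl oxazolidinone, with hydride delivery to the exocyclic carbonyl assisted by the β-hydroxyl, should give the diol without touching the α-centre and return the auxiliary.

**Step 4**
Reactants: 6 (2S,3S)-2-tert-butylbutane-1,3-diol
Product: 7 2-{[(2S,3S)-2-tert-butyl-3-hydroxybutyl]oxy}isoindoline-1,3-dione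
Conditions: N-hydroxyphthalimide, PPh3, DIAD, THF, 0 → 23 °C
Reagents that add atoms: N-hydroxyphthalimide O=C1c2ccccc2C(=O)N1O
Why: Mitsunobu reaction with the acidic N-hydroxyphthalimide should take place at the primary hydroxyl in preference to the more hindered secondary one, and no stereocentre is involved.

**Step 5**
Reactants: 7 2-{[(2S,3S)-2-tert-butyl-3-hydroxybutyl]oxy}isoindoline-1,3-dione
Product: 8 2-{[(2S)-2-acetyl-3,3-dimethylbutyl]oxy}isoindoline-1,3-dione
Conditions: Dess–Martin periodinane, CH2Cl2, 23 °C
Reagents that add atoms: none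
Why: Dess–Martin oxidation of the secondary alcohol under neutral conditions should give the C5 methyl ketone without base that could epimerise C6 or expel N-hydroxyphthalimide by E1cB elimination.

**Step 6**
Reactants: 8 2-{[(2S)-2-acetyl-3,3-dimethylbutyl]oxy}isoindoline-1,3-dione; 9 vinyltriphenylphosphonium bromide
Product: 12 (R)-α-cyclogeraniol [(1R)-2,6,6-trimethylcyclohex-2-en-1-yl]methanol, via phosphonium bromide 10 (not isolated), via ylide 11 (not isolated)
Conditions: fac-Ir(ppy)3 (1 mol %), Hantzsch ester (1.5 equiv, slow addition), MeCN, blue LEDs, 23 °C; then solvent switch to THF, KOtBu (2.1 equiv), 0 → 23 °C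
Reagents that add atoms: none
Why: Proposed new method: electron transfer from photoexcited fac-Ir(ppy)3 (Hantzsch ester as terminal reductant) should cleave the N–O bond to the C7 alkoxy radical, which abstracts a δ-hydrogen from a tert-butyl methyl through a six-membered transition state; the nucleophilic primary C2 radical then adds to the β-carbon of 9 (C2–C3), the electrophilic α-phosphonio radical takes hydrogen from the Hantzsch ester to give salt 10, and KOtBu converts 10 into ylide 11 for an intramolecular Wittig reaction with the C5 ketone (C4=C5). The closest known reactions are the photoredox δ-C(sp3)–H Giese alkylation of N-alkoxyphthalimides, the radical addition/Wittig sequence on vinylphosphonium salts and the Schweizer annulation; their merger into one ring-forming operation is the new element. The cyclohexene closes by 6-exo-trig attack of the ylide carbon C4 on the ketone carbon C5 followed by collapse of the oxaphosphetane, which can only give the cis endocyclic alkene. No stereocentre is created: C6 is carried from step 2, and C1 stays achiral because the three methyls are homotopic. The step needs hydrogen abstraction from the tert-butyl group to outrun abstraction from the acetyl methyl, β-scission with loss of formaldehyde and direct reduction of the alkoxy radical; nine polarity-matched δ-hydrogens against three polarity-mismatched α-keto hydrogens, and slow addition of the hydrogen donor, are relied on for this. Ylide formation at 0 °C with a stoichiometric amount of base should let ring closure outrun enolisation at C6 and retro-aldol cleavage.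

**Step 7**
Reactants: 12 (R)-α-cyclogeraniol
Product: 13 1-phenyl-5-({[(1R)-2,6,6-trimethylcyclohex-2-en-1-yl]methyl}sulfanyl)-1H-tetrazole
Conditions: 1-phenyl-1H-tetrazole-5-thiol, PPh3, DIAD, THF, 0 → 23 °C
Reagents that add atoms: 1-phenyl-1H-tetrazole-5-thiol Sc1nnnn1-c1ccccc1
Why: Mitsunobu thioetherification of the primary alcohol with the acidic, highly nucleophilic tetrazole thiol should proceed by SN2 displacement at C7 without touching C6.

**Step 8**
Reactants: 13 1-phenyl-5-({[(1R)-2,6,6-trimethylcyclohex-2-en-1-yl]methyl}sulfanyl)-1H-tetrazole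
Product: 14 1-phenyl-5-({[(1R)-2,6,6-trimethylcyclohex-2-en-1-yl]methyl}sulfonyl)-1H-tetrazole
Conditions: (NH4)6Mo7O24·4H2O (10 mol %), 30% H2O2, EtOH, 0 → 23 °C
Reagents that add atoms: hydrogen peroxide OO
Why: Molybdate-catalysed peroxide oxidation should take the sulfide to the sulfone much faster than it epoxidises the isolated trisubstituted ring alkene.

**Step 9**
Reactants: 14 1-phenyl-5-({[(1R)-2,6,6-trimethylcyclohex-2-en-1-yl]methyl}sulfonyl)-1H-tetrazole (2.3 equiv); 15 crocetindial
Product: 17 (6R,6'R)-ε,ε-carotene, via apocarotenal 16 (not isolated)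
Conditions: KN(SiMe3)2, THF, −78 °C; then 15, −78 → 23 °C, argon, dark; then n-heptane, reflux, crystallisation
Reagents that add atoms: none
Why: Twofold Julia–Kocienski olefination (addition of the metalated sulfone to each formyl group, Smiles rearrangement, loss of SO2 and tetrazololate) should form both C7=C8 bonds with E preference, thermal equilibration should convert residual 7Z isomer to the all-E polyene, and the non-acidic C6 centres are untouched.

**Compound list**
1 | (R)-4-benzyl-1,3-oxazolidin-2-one | O=C1N[C@H](Cc2ccccc2)CO1 | starting material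
2 | 3,3-dimethylbutanoyl chloride | CC(C)(C)CC(Cl)=O | starting material
3 | (4R)-4-benzyl-3-(3,3-dimethylbutanoyl)-1,3-oxazolidin-2-one | CC(C)(C)CC(=O)N1[C@H](Cc2ccccc2)COC1=O | intermediate
4 | acetaldehyde | CC=O | starting material
5 | (4R)-4-benzyl-3-[(2R,3S)-2-tert-butyl-3-hydroxybutanoyl]-1,3-oxazolidin-2-one | CC(C)(C)[C@H]([C@H](C)O)C(=O)N1[C@H](Cc2ccccc2)COC1=O | intermediate
6 | (2S,3S)-2-tert-butylbutane-1,3-diol | CC(C)(C)[C@H]([C@H](C)O)CO | intermediate
7 | 2-{[(2S,3S)-2-tert-butyl-3-hydroxybutyl]oxy}isoindoline-1,3-dione | CC(C)(C)[C@H]([C@H](C)O)CON1C(=O)c2ccccc2C1=O | intermediate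
8 | 2-{[(2S)-2-acetyl-3,3-dimethylbutyl]oxy}isoindoline-1,3-dione | CC(C)(C)[C@H](C(C)=O)CON1C(=O)c2ccccc2C1=O | intermediate
9 | vinyltriphenylphosphonium bromide | C=C[P+](c1ccccc1)(c1ccccc1)c1ccccc1.[Br-] | starting material
10 | [(4S)-4-(hydroxymethyl)-3,3-dimethyl-5-oxohexyl]triphenylphosphonium bromide (not isolated) | CC(C)(CCC[P+](c1ccccc1)(c1ccccc1)c1ccccc1)[C@H](C(C)=O)CO.[Br-] | intermediate
11 | (3S)-3-(hydroxymethyl)-4,4-dimethyl-7-(triphenyl-λ5-phosphanylidene)heptan-2-one (ylide, not isolated) | CC(C)(CCC=P(c1ccccc1)(c1ccccc1)c1ccccc1)[C@H](C(C)=O)CO | intermediate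
12 | (R)-α-cyclogeraniol, [(1R)-2,6,6-trimethylcyclohex-2-en-1-yl]methanol | CC1=CCCC(C)(C)[C@H]1CO | intermediate
13 | 1-phenyl-5-({[(1R)-2,6,6-trimethylcyclohex-2-en-1-yl]methyl}sulfanyl)-1H-tetrazole | CC1=CCCC(C)(C)[C@H]1CSc1nnnn1-c1ccccc1 | intermediate
14 | 1-phenyl-5-({[(1R)-2,6,6-trimethylcyclohex-2-en-1-yl]methyl}sulfonyl)-1H-tetrazole | CC1=CCCC(C)(C)[C@H]1CS(=O)(=O)c1nnnn1-c1ccccc1 | intermediate
15 | crocetindial, all-E 8,8'-diapocarotene-8,8'-dial | O=C/C(C)=C/C=C/C(C)=C/C=C/C=C(C)/C=C/C=C(C)/C=O | starting material
16 | (6R)-8'-apo-ε-caroten-8'-al (not isolated) | CC1=CCCC(C)(C)[C@H]1/C=C/C(C)=C/C=C/C(C)=C/C=C/C=C(C)/C=C/C=C(C)/C=O | intermediate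
17 | (6R,6'R)-ε,ε-carotene | CC1=CCCC(C)(C)[C@H]1/C=C/C(C)=C/C=C/C(C)=C/C=C/C=C(C)/C=C/C=C(C)/C=C/[C@H]1C(C)=CCCC1(C)C | target

Total step count: 9. Longest linear sequence: 9 steps (1 and 2 to 17).

**Steps most likely to fail**

1. Step 6. The alkoxy radical may be reduced by the hydrogen donor, lose formaldehyde by β-scission or abstract from the acetyl methyl before it reaches the tert-butyl group. The radical–polar half may also fail through retro-aldol cleavage or C6 epimerisation under base before ring closure. The fallback uses known chemistry, sets out from 8 and returns at 12; it keeps the hydrogen-atom transfer but removes the phosphonium, the hydrogen-donor termination and all base. Compound 8 would undergo the known photoredox δ-C(sp3)–H allylation of N-alkoxyphthalimides (fac-Ir(ppy)3, Hantzsch ester, allyl phenyl sulfone, MeCN, blue LEDs), in which the C2 radical is trapped by addition–fragmentation, to give (3S)-3-(hydroxymethyl)-4,4-dimethyloct-7-en-2-one F1. Non-basic Lombardo methylenation of the ketone (Zn, CH2Br2, TiCl4, THF) would give (2S)-3,3-dimethyl-2-(prop-1-en-2-yl)hept-6-en-1-ol F2. Ring-closing metathesis with the second-generation Hoveyda–Grubbs catalyst (CH2Cl2, 40 °C) would then close C4=C5 with loss of ethene and deliver 12.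

2. Step 9. The double olefination may give incomplete E selectivity at C7=C8, the metalated sulfone may self-condense, or the second formyl group may react sluggishly. The fallback sets out from 12 and returns at 17 by the classical C15 + C10 + C15 Wittig assembly. Buffered Dess–Martin oxidation of 12 would give (R)-α-cyclocitral F3, used at once. Wittig reaction with Ph3P=CHC(=O)CH3 (toluene, 80 °C) would give (R)-α-ionone F4. Addition of CH2=CHMgBr (THF, 0 °C) would give vinyl-α-ionol F5 as a mixture at the carbinol carbon. PPh3·HBr in MeOH would convert F5 with allylic transposition into [(2E,4E)-3-methyl-5-[(1R)-2,6,6-trimethylcyclohex-2-en-1-yl]penta-2,4-dien-1-yl]triphenylphosphonium bromide F6. Two equivalents of F6 with NaOMe and purchased 2,7-dimethylocta-2,4,6-trienedial (O=C/C(C)=C/C=C/C=C(C)/C=O), followed by thermal isomerisation in refluxing heptane, would give 17.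

3. Step 3. Hydride may attack the ring carbonyl of the oxazolidinone, because the α-tert-butyl group shields the exocyclic carbonyl, and open the auxiliary instead of releasing the diol. The fallback sets out from 5 and returns at 6 by hydrolysis then reduction. LiOH/H2O2 in THF/H2O at 0 °C, where hydroperoxide is selective for the exocyclic carbonyl of hindered imides, would give (2R,3S)-2-tert-butyl-3-hydroxybutanoic acid F7 and the recovered auxiliary. LiAlH4 in THF would then reduce F7 to 6.

**Further compounds**
F1 | step 6 | (3S)-3-(hydroxymethyl)-4,4-dimethyloct-7-en-2-one | C=CCCC(C)(C)[C@H](C(C)=O)CO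
F2 | step 6 | (2S)-3,3-dimethyl-2-(prop-1-en-2-yl)hept-6-en-1-ol | C=CCCC(C)(C)[C@H](C(C)=C)CO
F3 | step 9 | (R)-α-cyclocitral, (1R)-2,6,6-trimethylcyclohex-2-ene-1-carbaldehyde | CC1=CCCC(C)(C)[C@H]1C=O
F4 | step 9 | (R)-α-ionone, (3E)-4-[(1R)-2,6,6-trimethylcyclohex-2-en-1-yl]but-3-en-2-one | CC1=CCCC(C)(C)[C@H]1/C=C/C(C)=O
F5 | step 9 | vinyl-α-ionol, (1E)-3-methyl-1-[(1R)-2,6,6-trimethylcyclohex-2-en-1-yl]penta-1,4-dien-3-ol | CC1=CCCC(C)(C)[C@H]1/C=C/C(C)(O)C=C
F6 | step 9 | [(2E,4E)-3-methyl-5-[(1R)-2,6,6-trimethylcyclohex-2-en-1-yl]penta-2,4-dien-1-yl]triphenylphosphonium bromide | CC1=CCCC(C)(C)[C@H]1/C=C/C(C)=C/C[P+](c1ccccc1)(c1ccccc1)c1ccccc1.[Br-]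
F7 | step 3 | (2R,3S)-2-tert-butyl-3-hydroxybutanoic acid | CC(C)(C)[C@H]([C@H](C)O)C(=O)O
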